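## The problem

The target is a caged acyl ketal. Its left half is a bicyclo[2.2.2]oct-5-en-2-one, numbered here C1 (carbinol bridgehead), C2 (ketone), C3 (ether carbon bearing a prenyl group), C4 (oxygenated bridgehead), C5=C6 (alkene, carboxyl carbon on C5), C7 (CH2) and C8 (CH). C3 and C8 are tied by an O–C(CH3)2 bridge, so a tetrahydrofuran is fused across two of the three bridges. The C5 carboxyl and the C4 oxygen both end on one spiro carbon of a cyclohexene-1,4-dione that carries a second prenyl group and a fused 2,2-dimethyl-2H-pyran; that carbon is the acetal centre of a 1,3-dioxin-4-one. There are six stereocentres: C1, C3, C4 and C8 in the cage, and the spiro carbon with its neighbouring prenyl-bearing CH. C3 and C4 are adjacent, fully substituted, oxygenated carbons and must be set together with C8 before the cage closes; C1 then has no freedom, because the bridge can close only one way. The two centres on the dione ring sit on a ketal carbon and alpha to a ketone, can equilibrate, and are best left to the end under the influence of the finished cage. Fragile features are the two prenyl groups and the chromene alkene (acid, electrophilic oxidants, hydrogenation), the tertiary alpha-ketol at C1/C2 (ketol shift), the beta-hydroxy ketone relation between the C4 oxygen and C2 (retro-aldol once that hydroxyl is free) and the acyl ketal itself. The feature that allows a short cage closure is that the C1 hydroxyl and the C2 ketone form an acyloin: cutting C1–C2 by umpolung leaves an aldehyde on C3 and a ketone at C1 of a cis-fused bicycle.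

## Retrosynthesis

**Spiro ketal.** Both C–O bonds at the spiro carbon are cut. The ketal ether bond is opened first (retro-oxa-Michael) to the hydroxy quinone ester 31, which comes from silyl ether 30, and the ester bond then gives acid 24 and hydroxyquinone 29. The alternative order (ether first) would need an intermolecular attack of a hindered tertiary alcohol on a quinone. The cut removes two stereocentres and divides the molecule into two fragments of 17 and 16 carbons. The forward reaction must acylate the acidic quinone hydroxyl and then close a six-membered ring by 6-exo addition, with both new centres free to equilibrate.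

**Hydroxyquinone 29.** The pyran is cut at its O–C and C–C bonds to the quinone, giving dihydroxyquinone 27 and prenal 28. Quinone 27 goes back to 2-prenylphloroglucinol 26, and that to phloroglucinol 25 and prenyl bromide 6. Symmetry decides every regiochemical question: 25 has one kind of ring CH, 26 has only one pair of para-related OH/CH positions, and 27 has a single ring CH for the condensation.

**Acid 24.** The carboxyl is traced to a CH2O–MOM group in caged acyloin 21 through primary alcohol 22 and enal 23. The carboxyl must stay at the alcohol level until the cage exists, because an ester on C5 would make C6 a Michael acceptor for the acyl anion used in the next cut.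

**Cage (key cut).** The C1–C2 bond of 21 is cut to keto aldehyde 20. Neighbouring cuts (C1–C7, or the tetrahydrofuran bonds) need radical or ylide chemistry on an already assembled bicyclooctenone. This cut uses the native 1,2-dioxygen pattern, removes one ring and one stereocentre, and leaves a fused bicycle with three stereocentres. The forward step needs an acyl anion that adds 1,2 to an enone carbonyl under conditions that neither enolise the ketone nor cleave the beta-oxygenated aldehyde.

**Enone and aldehyde of 20.** The aldehyde and the enone carbonyl are traced to diol 19, and that to enone ester 18. The C–CH2OMOM bond of 18 is cut with 1,3-transposition of the carbonyl: 18 arises from tertiary allylic alcohol 17, made from enone 15 and stannane 16. Enone 15 comes from ketone 13, and that from ketol 12. This places the side chain and the enone in three operations from a plain cyclohexanone.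

**Ring-fusion carbinol.** The bond from the carbinol carbon to the ketone carbon in 12 is cut to keto aldehyde 11. An external acyl anion would add to the ring ketone anti to the neighbouring side chain, which gives the wrong trans relation. Delivery from the side chain itself can only give the cis-fused ring, with the hydroxyl cis to the ring-fusion hydrogen. The same reaction type as the key step is therefore used once more.

**Side chain and C8 centre.** Aldehyde 11 comes from allyl ketone 10 by adding CO and H2. The allyl C–C bond of 10 is cut to enol carbonate 9, made from ketone 7 and allyl chloroformate 8. The new centre is 1,3 to the existing one, so substrate bias is expected to be weak and a chiral catalyst must decide.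

**Tetrahydrofuran.** The prenyl bond of 7 is cut to beta-keto ester 5 and prenyl bromide 6; this step introduces the absolute configuration. The ring O–C bond of 5 is cut to diazo ester 4, which comes from hydroxy keto ester 3, made from tert-butyl acetoacetate 1 and acetone 2. Closing the ring by O–H insertion fixes the position of the ketone unambiguously.

## Roads not taken

**Alternative 1:** The tetrahydrofuran O–C3 bond and the bond from C3 to the prenyl CH2 are cut together. A bicyclic diazoketone A1 carrying a 1,1-dimethylallyl ether on the C8 side chain would give a rhodium carbenoid. The ether oxygen captures it, and a [2,3]-shift of the allyl unit delivers the bis-silylated caged ester A2. The merits are real: the most congested centre (C3) and the prenyl group appear in one step, the cage dictates the configuration, and the carboxyl is already an ester, which saves the late redox steps of the chosen plan. The weak points are the di-tertiary ether needed in A1, which is hard to make, competing cyclopropanation of the cage alkene and [1,2]-shift, and the need for a separate asymmetric synthesis of an oxygenated bicyclooctenone. Against the shorter end-game, the chosen plan sets C3 early by a catalytic asymmetric alkylation on a simple keto ester.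

**Alternative 2:** The C3–C4 bond and a relay bond to C5 are cut. An alkoxyketene released from acid chloride A3 would add [2+2] across the tethered silyl enol ether of a 1,4-disiloxycyclohexadiene to give vinylcyclobutanone A4, and a 1,3-acyl shift would then expand it to the cage. This is the most step-economic of the roads: two adjacent quaternary centres and two C–C bonds form at once, and strain release drives the cage closure. For this target the diene in A3 is a bis-enol ether of a 1,4-dione and is prone to aromatise. The reacting enol ether is conjugated to an ester and is therefore a poor ketene partner. The ketene precursor again needs a tertiary alkyl ether of an alpha-hydroxy acid, and the acyl shift competes with cycloreversion. The chosen plan is longer, but each of its bonds is made by a reaction with close precedent under mild conditions.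

**Alternative 3:** The C1–C7 bond is cut. A tertiary alpha-alkoxy-alpha-keto radical from selenide A5 would add 6-endo to the terminal carbon of an exocyclic methylene at C8 and give caged ester A6. It is stereoconvergent and neutral, so it avoids the base-induced enolisation that threatens the chosen key step, and it carries the carboxyl as an ester. The radical, however, is captodative and also allylic to the enoate, so addition to an unactivated alkene should be slow and may occur through the wrong terminus. Selenide A5 also already contains both quaternary centres and the cis-fused bicycle, so it is no easier to reach than keto aldehyde 20. The chosen plan closes the same ring with an organocatalyst and no tin; it pays for this with two extra redox steps.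

Key step: step 15

**Assumptions.** The hand of the phase-transfer catalyst (step 4) and of the bisphosphine ligand (step 6) that gives the drawn configurations must be assigned by experiment. The configuration of the spiro ketal carbon and of the adjacent prenyl-bearing CH in the target is taken to be the thermodynamically preferred one, since both centres can equilibrate by retro-oxa-Michael addition and enolisation.

## Route

Step 1
Reactants: 1 tert-butyl acetoacetate; 2 acetone
Product: 3 tert-butyl 5-hydroxy-5-methyl-3-oxohexanoate
Conditions: LiN(i-Pr)2 (2.2 equiv), THF, −78 → 0 °C; then 2, −78 °C; AcOH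
Reagents that add atoms: none
Why: Aldol addition of the acetoacetate dianion, which reacts only at its terminal carbon; the tert-butyl ester prevents lactonisation of the delta-hydroxy ester.

Step 2
Reactants: 3 tert-butyl 5-hydroxy-5-methyl-3-oxohexanoate
Product: 4 tert-butyl 2-diazo-5-hydroxy-5-methyl-3-oxohexanoate
Conditions: 4-acetamidobenzenesulfonyl azide, Et3N, MeCN, 0 → 23 °C
Reagents that add atoms: 4-acetamidobenzenesulfonyl azide, CC(=O)Nc1ccc(cc1)S(=O)(=O)N=[N+]=[N-]
Why: Regitz diazo transfer to the active methylene of a beta-keto ester; the tertiary alcohol does not interfere.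

Step 3
Reactants: 4 tert-butyl 2-diazo-5-hydroxy-5-methyl-3-oxohexanoate
Product: 5 tert-butyl 5,5-dimethyl-3-oxotetrahydrofuran-2-carboxylate (racemic)
Conditions: Rh2(OAc)4 (1 mol%), CH2Cl2, 40 °C
Reagents that add atoms: none
Why: Intramolecular O–H insertion of the rhodium carbenoid closes the five-membered ether and places the ketone unambiguously next to the ester-bearing carbon; the new centre is enolisable and is set in step 4.

Step 4
Reactants: 5 tert-butyl 5,5-dimethyl-3-oxotetrahydrofuran-2-carboxylate; 6 prenyl bromide
Product: 7 tert-butyl (2R)-5,5-dimethyl-2-(3-methylbut-2-en-1-yl)-3-oxotetrahydrofuran-2-carboxylate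
Conditions: chiral N-spiro bis(binaphthyl)ammonium bromide with 3,4,5-trifluorophenyl groups (1 mol%), CsOH·H2O, toluene, −40 °C
Reagents that add atoms: none
Why: Asymmetric phase-transfer C-alkylation of a cyclic beta-keto tert-butyl ester; the chiral ammonium–enolate ion pair shields one face and sets the quaternary ether carbon, the source of absolute configuration for the whole route.

Step 5
Reactants: 7 tert-butyl (2R)-5,5-dimethyl-2-(3-methylbut-2-en-1-yl)-3-oxotetrahydrofuran-2-carboxylate; 8 allyl chloroformate
Product: 9 tert-butyl (2R)-3-{[(allyloxy)carbonyl]oxy}-5,5-dimethyl-2-(3-methylbut-2-en-1-yl)-2,5-dihydrofuran-2-carboxylate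
Conditions: KN(SiMe3)2, THF, −78 °C; then 8
Reagents that add atoms: none
Why: O-acylation of the potassium enolate, which can form on one side only; loss of the ring oxygen from the enolate would be a retro-5-endo-trig process and is stereoelectronically disfavoured.

Step 6
Reactants: 9 tert-butyl (2R)-3-{[(allyloxy)carbonyl]oxy}-5,5-dimethyl-2-(3-methylbut-2-en-1-yl)-2,5-dihydrofuran-2-carboxylate
Product: 10 tert-butyl (2R,4S)-4-allyl-5,5-dimethyl-2-(3-methylbut-2-en-1-yl)-3-oxotetrahydrofuran-2-carboxylate (allyl cis to the ester)
Conditions: Pd2(dba)3·CHCl3 (2.5 mol%), (R,R)- or (S,S)-N,N′-(cyclohexane-1,2-diyl)bis[2-(diphenylphosphanyl)benzamide] (5.5 mol%), toluene, 23 °C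
Reagents that add atoms: none
Why: Decarboxylative asymmetric allylic alkylation (Tsuji–Trost type): zerovalent palladium ionises the allyl carbonate, CO2 is lost and the enolate recombines with the allyl complex inside the chiral pocket. The ligand rather than the remote quaternary centre selects the face, and the neutral conditions preserve the epimerisable centre.

Step 7
Reactants: 10 tert-butyl (2R,4S)-4-allyl-5,5-dimethyl-2-(3-methylbut-2-en-1-yl)-3-oxotetrahydrofuran-2-carboxylate
Product: 11 tert-butyl (2R,4S)-5,5-dimethyl-2-(3-methylbut-2-en-1-yl)-3-oxo-4-(4-oxobutyl)tetrahydrofuran-2-carboxylate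
Conditions: Rh(acac)(CO)2 (1 mol%), Xantphos (2 mol%), CO/H2 (1:1, 10 bar), toluene, 70 °C
Reagents that add atoms: carbon monoxide, [C-]#[O+] (H2 adds hydrogen only)
Why: Linear-selective hydroformylation of the monosubstituted alkene with a wide-bite-angle diphosphine; the trisubstituted prenyl alkene and the ketone are inert under these conditions.

Step 8
Reactants: 11 tert-butyl (2R,4S)-5,5-dimethyl-2-(3-methylbut-2-en-1-yl)-3-oxo-4-(4-oxobutyl)tetrahydrofuran-2-carboxylate
Product: 12 tert-butyl (1R,3aR,7aR)-7a-hydroxy-3,3-dimethyl-1-(3-methylbut-2-en-1-yl)-7-oxooctahydroisobenzofuran-1-carboxylate (cis-fused; ester cis to the new ring)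
Conditions: 2-mesityl-6,7-dihydro-5H-pyrrolo[2,1-c][1,2,4]triazol-2-ium chloride (10 mol%), Et3N (10 mol%), THF, 23 °C
Reagents that add atoms: none
Why: Carbene-catalysed intramolecular crossed aldehyde–ketone benzoin reaction: the Breslow intermediate of the side-chain aldehyde adds to the activated ring ketone and closes a six-membered acyloin. Because the acyl carbon is delivered from the side chain, the ring fusion must be cis and the carbinol oxygen ends trans to the chain, which an external acyl anion would not give.

Step 9
Reactants: 12 tert-butyl (1R,3aR,7aR)-7a-hydroxy-3,3-dimethyl-1-(3-methylbut-2-en-1-yl)-7-oxooctahydroisobenzofuran-1-carboxylate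
Product: 13 tert-butyl (1R,3aS,7aR)-3,3-dimethyl-1-(3-methylbut-2-en-1-yl)-7-oxo-7a-[(triethylsilyl)oxy]octahydroisobenzofuran-1-carboxylate
Conditions: Et3SiOTf, 2,6-lutidine, CH2Cl2, −78 → 0 °C
Reagents that add atoms: triethylsilyl trifluoromethanesulfonate, CC[Si](CC)(CC)OS(=O)(=O)C(F)(F)F
Why: Silyl triflates silylate hindered tertiary alcohols; the silyl ether later blocks retro-aldol cleavage and ketol shift and is removed only in the last step.

Step 10
Reactants: 13 tert-butyl (1R,3aS,7aR)-3,3-dimethyl-1-(3-methylbut-2-en-1-yl)-7-oxo-7a-[(triethylsilyl)oxy]octahydroisobenzofuran-1-carboxylate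
Product: 15 tert-butyl (1R,3aS,7aR)-3,3-dimethyl-1-(3-methylbut-2-en-1-yl)-7-oxo-7a-[(triethylsilyl)oxy]-1,3,3a,4,7,7a-hexahydroisobenzofuran-1-carboxylate, via trimethylsilyl enol ether 14 (not isolated)
Conditions: LiN(SiMe3)2, Me3SiCl, THF, −78 °C; then Pd(OAc)2 (1.1 equiv), MeCN, 23 °C
Reagents that add atoms: chlorotrimethylsilane, C[Si](C)(C)Cl (present in intermediate 14 only)
Why: Saegusa–Ito oxidation; the ketone has one enolisable side only, so the enol ether and the enone are regiodefined, and divalent palladium does not affect the prenyl group at room temperature.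

Step 11
Reactants: 15 tert-butyl (1R,3aS,7aR)-3,3-dimethyl-1-(3-methylbut-2-en-1-yl)-7-oxo-7a-[(triethylsilyl)oxy]-1,3,3a,4,7,7a-hexahydroisobenzofuran-1-carboxylate; 16 tributyl[(methoxymethoxy)methyl]stannane
Product: 17 tert-butyl (1R,3aS,7aS)-7-hydroxy-7-[(methoxymethoxy)methyl]-3,3-dimethyl-1-(3-methylbut-2-en-1-yl)-7a-[(triethylsilyl)oxy]-1,3,3a,4,7,7a-hexahydroisobenzofuran-1-carboxylate (mixture at C7)
Conditions: 16, n-BuLi, THF, −78 °C; then 15, −78 °C; AcOH
Reagents that add atoms: none
Why: Tin–lithium exchange gives an alkoxymethyllithium that adds 1,2 to the enone faster than to the neopentyl tert-butyl ester; the configuration of the new carbinol is irrelevant because it is destroyed in step 12.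

Step 12
Reactants: 17 tert-butyl (1R,3aS,7aS)-7-hydroxy-7-[(methoxymethoxy)methyl]-3,3-dimethyl-1-(3-methylbut-2-en-1-yl)-7a-[(triethylsilyl)oxy]-1,3,3a,4,7,7a-hexahydroisobenzofuran-1-carboxylate
Product: 18 tert-butyl (1R,3aS,7aS)-7-[(methoxymethoxy)methyl]-3,3-dimethyl-1-(3-methylbut-2-en-1-yl)-5-oxo-7a-[(triethylsilyl)oxy]-1,3,3a,4,5,7a-hexahydroisobenzofuran-1-carboxylate
Conditions: [C5H5NH][CrO3Cl] (3 equiv), 4 Å molecular sieves, CH2Cl2, 23 °C
Reagents that add atoms: none
Why: Dauben–Babler oxidative transposition: the chromate ester of the tertiary allylic alcohol undergoes a [3,3] shift and the secondary allylic chromate is oxidised, which puts the ketone beta to the ring-fusion CH and the CH2OMOM group on the alkene.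

Step 13
Reactants: 18 tert-butyl (1R,3aS,7aS)-7-[(methoxymethoxy)methyl]-3,3-dimethyl-1-(3-methylbut-2-en-1-yl)-5-oxo-7a-[(triethylsilyl)oxy]-1,3,3a,4,5,7a-hexahydroisobenzofuran-1-carboxylate
Product: 19 (1S,3aS,7aS)-1-(hydroxymethyl)-7-[(methoxymethoxy)methyl]-3,3-dimethyl-1-(3-methylbut-2-en-1-yl)-7a-[(triethylsilyl)oxy]-1,3,3a,4,5,7a-hexahydroisobenzofuran-5-ol (mixture at C5)
Conditions: (i-Bu)2AlH (6 equiv), CH2Cl2, −78 → 23 °C; Rochelle salt
Reagents that add atoms: none
Why: Exhaustive hydride reduction: the ester gives the primary alcohol and the enone undergoes clean 1,2-reduction; no reagent reduces the hindered ester selectively beside the enone, so both are reduced and re-oxidised.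

Step 14
Reactants: 19 (1S,3aS,7aS)-1-(hydroxymethyl)-7-[(methoxymethoxy)methyl]-3,3-dimethyl-1-(3-methylbut-2-en-1-yl)-7a-[(triethylsilyl)oxy]-1,3,3a,4,5,7a-hexahydroisobenzofuran-5-ol
Product: 20 (1R,3aS,7aS)-7-[(methoxymethoxy)methyl]-3,3-dimethyl-1-(3-methylbut-2-en-1-yl)-5-oxo-7a-[(triethylsilyl)oxy]-1,3,3a,4,5,7a-hexahydroisobenzofuran-1-carbaldehyde
Conditions: Dess–Martin periodinane (3 equiv), CH2Cl2, 23 °C
Reagents that add atoms: none
Why: Dess–Martin oxidation of both alcohols under near-neutral conditions; the aldehyde has no alpha hydrogen and the beta oxygen is silylated, so neither epimerisation nor retro-aldol cleavage is possible.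

Step 15
Reactants: 20 (1R,3aS,7aS)-7-[(methoxymethoxy)methyl]-3,3-dimethyl-1-(3-methylbut-2-en-1-yl)-5-oxo-7a-[(triethylsilyl)oxy]-1,3,3a,4,5,7a-hexahydroisobenzofuran-1-carbaldehyde
Product: 21 (1R,3aS,5R,7aS)-5-hydroxy-7-[(methoxymethoxy)methyl]-3,3-dimethyl-1-(3-methylbut-2-en-1-yl)-7a-[(triethylsilyl)oxy]-1,3,3a,4,5,7a-hexahydro-1,5-methanoisobenzofuran-8-one (caged acyloin)
Conditions: 2-mesityl-6,7-dihydro-5H-pyrrolo[2,1-c][1,2,4]triazol-2-ium chloride (20 mol%), DBU (20 mol%), toluene, 40 °C
Reagents that add atoms: none
Why: The triazolylidene adds to the non-enolisable aldehyde and proton transfer gives the Breslow intermediate, an acyl-anion equivalent on the same face of the tetrahydrofuran as the cyclohexenone; it adds 1,2 to the ring ketone and loss of the carbene releases acyloin 21. The closest known reaction type is the carbene-catalysed intramolecular crossed aldehyde–ketone benzoin reaction, used here for a bridged instead of a fused ring. The closure is 6-exo-trig at the carbonyl carbon and completes the bicyclo[2.2.2]octenone through a boat-like arrangement that the cis-fused bicycle already approximates. The only new stereocentre, the carbinol bridgehead, is fixed by the ring-fusion centres and the quaternary ether carbon, because the two-atom bridge can span the ring on one face only. Conjugate addition is excluded because attack at the enone beta carbon would give a four-membered ring and the alkene carries a CH2OMOM group and no carbonyl; self-condensation and internal redox are excluded by the quaternary alpha carbon and the poor leaving-group ability of the ring ether oxygen. Aldol closure from the CH2 next to the ketone onto the aldehyde is the main competitor and is held back by using no more base than azolium salt, and the silyl ether on the neighbouring oxygen points away from the reacting face.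

Step 16
Reactants: 21 caged acyloin
Product: 22 (1R,3aS,5R,7aS)-5-hydroxy-7-(hydroxymethyl)-3,3-dimethyl-1-(3-methylbut-2-en-1-yl)-7a-[(triethylsilyl)oxy]-1,3,3a,4,5,7a-hexahydro-1,5-methanoisobenzofuran-8-one
Conditions: Me2BBr (2 equiv), CH2Cl2, −78 °C; then NaHCO3, THF/H2O
Reagents that add atoms: none
Why: Lewis-acid cleavage of the methoxymethyl acetal at low temperature; the hindered tertiary silyl ether, the alkenes and the ketol are left intact.

Step 17
Reactants: 22 allylic alcohol
Product: 24 (1R,3aS,5R,7aS)-5-hydroxy-3,3-dimethyl-1-(3-methylbut-2-en-1-yl)-8-oxo-7a-[(triethylsilyl)oxy]-1,3,3a,4,5,7a-hexahydro-1,5-methanoisobenzofuran-7-carboxylic acid, via enal 23 (not isolated)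
Conditions: MnO2, CH2Cl2, 23 °C; filter; then NaClO2, NaH2PO4, 2-methyl-2-butene, t-BuOH/H2O, 0 °C
Reagents that add atoms: sodium chlorite, [Na+].[O-]Cl=O
Why: Allylic oxidation with MnO2 followed by Pinnick oxidation; both are selective for the primary allylic position, tertiary alcohols are untouched, and the scavenger protects the prenyl group from hypochlorite.

Step 18
Reactants: 25 phloroglucinol; 6 prenyl bromide
Product: 26 2-(3-methylbut-2-en-1-yl)benzene-1,3,5-triol
Conditions: 25 (3 equiv), DBU, THF, 0 → 23 °C
Reagents that add atoms: none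
Why: C-alkylation of the ambident phloroglucinol anion; the three ring CH positions are equivalent, so one mono-prenyl product forms, and excess triol limits over-alkylation.

Step 19
Reactants: 26 2-(3-methylbut-2-en-1-yl)benzene-1,3,5-triol
Product: 27 2,6-dihydroxy-3-(3-methylbut-2-en-1-yl)cyclohexa-2,5-diene-1,4-dione
Conditions: K2[ON(SO3)2] (2.5 equiv), KH2PO4, H2O/acetone, 0 °C
Reagents that add atoms: potassium nitrosodisulfonate, [K+].[K+].[O-]S(=O)(=O)N([O])S([O-])(=O)=O
Why: Teuber oxidation of a phenol with a free para position to the para-quinone; the only hydroxyl whose para position is blocked is the one opposite the prenyl group, so one quinone results, and the nitroxyl radical does not attack the alkene.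

Step 20
Reactants: 27 2,6-dihydroxy-3-(3-methylbut-2-en-1-yl)cyclohexa-2,5-diene-1,4-dione; 28 3-methylbut-2-enal
Product: 29 7-hydroxy-2,2-dimethyl-6-(3-methylbut-2-en-1-yl)-2H-chromene-5,8-dione
Conditions: pyridine, 100 °C
Reagents that add atoms: none
Why: Knoevenagel condensation at the single ring CH of the vinylogous acid, then oxa-6π electrocyclisation of the dienone. Closure onto the oxygen next to the central carbonyl gives the para-quinone isomer, which should prevail because the electrocyclisation is reversible.

Step 21
Reactants: 24 caged acid; 29 7-hydroxy-2,2-dimethyl-6-(3-methylbut-2-en-1-yl)-2H-chromene-5,8-dione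
Product: 30 2,2-dimethyl-6-(3-methylbut-2-en-1-yl)-5,8-dioxo-5,8-dihydro-2H-chromen-7-yl ester of acid 24
Conditions: EDC·HCl, DMAP (cat.), CH2Cl2, 0 → 23 °C
Reagents that add atoms: none
Why: Steglich esterification; the acidic quinone hydroxyl is the only acylable oxygen, since both remaining alcohols are tertiary or silylated.

Step 22
Reactants: 30 quinone ester
Product: 32 CNP0222516.1, via hydroxy quinone ester 31 (not isolated)
Conditions: HF·pyridine, pyridine, THF, 0 → 23 °C
Reagents that add atoms: none
Why: Desilylation frees the tertiary hydroxyl, which adds to the acyloxy-bearing quinone carbon (intramolecular oxa-Michael addition, 6-exo-trig); tautomerisation of the enol gives the ene-dione. The spiro ketal carbon and the adjacent CH are formed reversibly (retro-addition, enolisation), so the cage should steer them to the more stable arrangement, and the weakly basic medium avoids retro-aldol cleavage.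

## Compound list

1 | tert-butyl acetoacetate | CC(=O)CC(=O)OC(C)(C)C | starting material
2 | acetone | CC(C)=O | starting material
3 | tert-butyl 5-hydroxy-5-methyl-3-oxohexanoate | CC(C)(O)CC(=O)CC(=O)OC(C)(C)C | intermediate
4 | tert-butyl 2-diazo-5-hydroxy-5-methyl-3-oxohexanoate | CC(C)(O)CC(=O)C(=[N+]=[N-])C(=O)OC(C)(C)C | intermediate
5 | tert-butyl 5,5-dimethyl-3-oxotetrahydrofuran-2-carboxylate (racemic) | CC1(C)CC(=O)C(O1)C(=O)OC(C)(C)C | intermediate
6 | prenyl bromide (1-bromo-3-methylbut-2-ene) | CC(C)=CCBr | starting material
7 | tert-butyl (2R)-5,5-dimethyl-2-(3-methylbut-2-en-1-yl)-3-oxotetrahydrofuran-2-carboxylate | C1C(C)(C)O[C@@](CC=C(C)C)(C(=O)OC(C)(C)C)C1=O | intermediate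
8 | allyl chloroformate | C=CCOC(Cl)=O | starting material
9 | tert-butyl (2R)-3-{[(allyloxy)carbonyl]oxy}-5,5-dimethyl-2-(3-methylbut-2-en-1-yl)-2,5-dihydrofuran-2-carboxylate | CC1(C)C=C(OC(=O)OCC=C)[C@](CC=C(C)C)(C(=O)OC(C)(C)C)O1 | intermediate
10 | tert-butyl (2R,4S)-4-allyl-5,5-dimethyl-2-(3-methylbut-2-en-1-yl)-3-oxotetrahydrofuran-2-carboxylate | C=CC[C@H]1C(C)(C)O[C@@](CC=C(C)C)(C(=O)OC(C)(C)C)C1=O | intermediate
11 | tert-butyl (2R,4S)-5,5-dimethyl-2-(3-methylbut-2-en-1-yl)-3-oxo-4-(4-oxobutyl)tetrahydrofuran-2-carboxylate | O=CCCC[C@H]1C(C)(C)O[C@@](CC=C(C)C)(C(=O)OC(C)(C)C)C1=O | intermediate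
12 | tert-butyl (1R,3aR,7aR)-7a-hydroxy-3,3-dimethyl-1-(3-methylbut-2-en-1-yl)-7-oxooctahydroisobenzofuran-1-carboxylate | O=C1CCC[C@H]4C(C)(C)O[C@@](CC=C(C)C)(C(=O)OC(C)(C)C)[C@@]14O | intermediate
13 | tert-butyl (1R,3aS,7aR)-3,3-dimethyl-1-(3-methylbut-2-en-1-yl)-7-oxo-7a-[(triethylsilyl)oxy]octahydroisobenzofuran-1-carboxylate | O=C1CCC[C@H]4C(C)(C)O[C@@](CC=C(C)C)(C(=O)OC(C)(C)C)[C@@]14O[Si](CC)(CC)CC | intermediate
14 | trimethylsilyl enol ether of 13 (C6=C7 enol ether; not isolated) | C[Si](C)(C)OC1=CCC[C@H]4C(C)(C)O[C@@](CC=C(C)C)(C(=O)OC(C)(C)C)[C@@]14O[Si](CC)(CC)CC | intermediate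
15 | tert-butyl (1R,3aS,7aR)-3,3-dimethyl-1-(3-methylbut-2-en-1-yl)-7-oxo-7a-[(triethylsilyl)oxy]-1,3,3a,4,7,7a-hexahydroisobenzofuran-1-carboxylate | O=C1C=CC[C@H]4C(C)(C)O[C@@](CC=C(C)C)(C(=O)OC(C)(C)C)[C@@]14O[Si](CC)(CC)CC | intermediate
16 | tributyl[(methoxymethoxy)methyl]stannane | CCCC[Sn](CCCC)(CCCC)COCOC | starting material
17 | tert-butyl (1R,3aS,7aS)-7-hydroxy-7-[(methoxymethoxy)methyl]-3,3-dimethyl-1-(3-methylbut-2-en-1-yl)-7a-[(triethylsilyl)oxy]-1,3,3a,4,7,7a-hexahydroisobenzofuran-1-carboxylate (mixture at C7) | COCOCC1(O)C=CC[C@H]4C(C)(C)O[C@@](CC=C(C)C)(C(=O)OC(C)(C)C)[C@@]14O[Si](CC)(CC)CC | intermediate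
18 | tert-butyl (1R,3aS,7aS)-7-[(methoxymethoxy)methyl]-3,3-dimethyl-1-(3-methylbut-2-en-1-yl)-5-oxo-7a-[(triethylsilyl)oxy]-1,3,3a,4,5,7a-hexahydroisobenzofuran-1-carboxylate | COCOCC1=CC(=O)C[C@H]4C(C)(C)O[C@@](CC=C(C)C)(C(=O)OC(C)(C)C)[C@@]14O[Si](CC)(CC)CC | intermediate
19 | (1S,3aS,7aS)-1-(hydroxymethyl)-7-[(methoxymethoxy)methyl]-3,3-dimethyl-1-(3-methylbut-2-en-1-yl)-7a-[(triethylsilyl)oxy]-1,3,3a,4,5,7a-hexahydroisobenzofuran-5-ol (mixture at C5) | COCOCC1=CC(O)C[C@H]4C(C)(C)O[C@@](CC=C(C)C)(CO)[C@@]14O[Si](CC)(CC)CC | intermediate
20 | (1R,3aS,7aS)-7-[(methoxymethoxy)methyl]-3,3-dimethyl-1-(3-methylbut-2-en-1-yl)-5-oxo-7a-[(triethylsilyl)oxy]-1,3,3a,4,5,7a-hexahydroisobenzofuran-1-carbaldehyde | COCOCC1=CC(=O)C[C@H]4C(C)(C)O[C@@](CC=C(C)C)(C=O)[C@@]14O[Si](CC)(CC)CC | intermediate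
21 | (1R,3aS,5R,7aS)-5-hydroxy-7-[(methoxymethoxy)methyl]-3,3-dimethyl-1-(3-methylbut-2-en-1-yl)-7a-[(triethylsilyl)oxy]-1,3,3a,4,5,7a-hexahydro-1,5-methanoisobenzofuran-8-one (caged acyloin) | COCOCC1=C[C@]3(O)C[C@H]4C(C)(C)O[C@@](CC=C(C)C)(C3=O)[C@@]14O[Si](CC)(CC)CC | intermediate
22 | (1R,3aS,5R,7aS)-5-hydroxy-7-(hydroxymethyl)-3,3-dimethyl-1-(3-methylbut-2-en-1-yl)-7a-[(triethylsilyl)oxy]-1,3,3a,4,5,7a-hexahydro-1,5-methanoisobenzofuran-8-one | OCC1=C[C@]3(O)C[C@H]4C(C)(C)O[C@@](CC=C(C)C)(C3=O)[C@@]14O[Si](CC)(CC)CC | intermediate
23 | caged enal: 7-carbaldehyde corresponding to 22 (not isolated) | O=CC1=C[C@]3(O)C[C@H]4C(C)(C)O[C@@](CC=C(C)C)(C3=O)[C@@]14O[Si](CC)(CC)CC | intermediate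
24 | (1R,3aS,5R,7aS)-5-hydroxy-3,3-dimethyl-1-(3-methylbut-2-en-1-yl)-8-oxo-7a-[(triethylsilyl)oxy]-1,3,3a,4,5,7a-hexahydro-1,5-methanoisobenzofuran-7-carboxylic acid | OC(=O)C1=C[C@]3(O)C[C@H]4C(C)(C)O[C@@](CC=C(C)C)(C3=O)[C@@]14O[Si](CC)(CC)CC | intermediate
25 | phloroglucinol (benzene-1,3,5-triol) | Oc1cc(O)cc(O)c1 | starting material
26 | 2-(3-methylbut-2-en-1-yl)benzene-1,3,5-triol | CC(C)=CCc1c(O)cc(O)cc1O | intermediate
27 | 2,6-dihydroxy-3-(3-methylbut-2-en-1-yl)cyclohexa-2,5-diene-1,4-dione | CC(C)=CCC1=C(O)C(=O)C(O)=CC1=O | intermediate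
28 | 3-methylbut-2-enal (prenal) | CC(C)=CC=O | starting material
29 | 7-hydroxy-2,2-dimethyl-6-(3-methylbut-2-en-1-yl)-2H-chromene-5,8-dione | CC(C)=CCC1=C(O)C(=O)C2=C(C=CC(C)(C)O2)C1=O | intermediate
30 | 2,2-dimethyl-6-(3-methylbut-2-en-1-yl)-5,8-dioxo-5,8-dihydro-2H-chromen-7-yl ester of acid 24 (tertiary oxygen silylated) | CC(C)=CCC1=C(OC(=O)C3=C[C@]4(O)C[C@H]5C(C)(C)O[C@@](CC=C(C)C)(C4=O)[C@@]35O[Si](CC)(CC)CC)C(=O)C2=C(C=CC(C)(C)O2)C1=O | intermediate
31 | hydroxy quinone ester: 30 with the tertiary hydroxyl free (not isolated) | CC(C)=CCC1=C(OC(=O)C3=C[C@]4(O)C[C@H]5C(C)(C)O[C@@](CC=C(C)C)(C4=O)[C@@]35O)C(=O)C2=C(C=CC(C)(C)O2)C1=O | intermediate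
32 | CNP0222516.1 | CC(C)=CC[C@H]1C(=O)C2=C(OC(C)(C)C=C2)C(=O)[C@@]12OC(=O)C1=C[C@]3(O)C[C@H]4C(C)(C)O[C@@](CC=C(C)C)(C3=O)[C@@]14O2 | target

## Step count and risks

Total: 22 steps. Longest linear sequence: 19 steps (steps 1–17, 21 and 22); steps 18–20 make the quinone fragment.

Least certain steps:

**Step 15 (key step).** The most likely failure is base-induced enolisation of the CH2 next to the enone ketone, followed by aldol closure onto the aldehyde, which sits on the same face. Slow carbene addition to the hindered aldehyde and reversal of the benzoin step are further risks. Fallback: from 20, a reductive pinacol cyclisation between aldehyde and ketone carbonyl (TiCl3(DME)1.5, Zn–Cu, DME) would give the bridged diol F1. Oxidation of its secondary carbinol with Dess–Martin periodinane returns to the route at 21.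

**Step 6.** Facial selection at the carbon alpha to the ketone may be poor if ligand and existing centre are mismatched, and the new centre can erode by enolisation. Fallback: from 7, direct enolate alkylation (LiN(SiMe3)2, allyl bromide) would give 10 together with its (2R,4R) epimer F2. The two are separated and F2 is recycled by base equilibration, so control comes from separation and recycling rather than from the catalyst; the route is rejoined at 10.

**Step 8.** The side-chain-bearing centre may epimerise before ring closure, and the enolisable aldehyde may undergo aldol addition to the ketone. Fallback: from 11, ketyl–carbonyl cyclisation with SmI2 (THF, t-BuOH, −78 °C) would give the cis-fused diol F3. Oxidation of its secondary alcohol (Dess–Martin periodinane) returns to the route at 12.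

**Step 19.** The electron-rich triol may undergo oxidative coupling or over-oxidation, and the strongly acidic product may be lost to the aqueous phase. Fallback: the quinone is built before the prenyl group. Commercial 2,6-dimethoxy-1,4-benzoquinone F4 is mono-hydrolysed (aq. NaOH, then acid) to 2-hydroxy-6-methoxy-1,4-benzoquinone F5. Condensation with prenal 28 as in step 20 gives 7-methoxy-2,2-dimethyl-2H-chromene-5,8-dione F6. Hydrolysis of the vinylogous ester gives 7-hydroxy-2,2-dimethyl-2H-chromene-5,8-dione F7, whose lithium salt is C-alkylated with prenyl bromide 6 in DMSO at its only free ring position. This returns to the route at 29.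

**Step 22.** Ring closure may stop at an equilibrium mixture, or settle on the other spiro epimer, and the liberated tertiary alcohol may undergo retro-aldol cleavage if the medium is too basic. Fallback: the ring is formed as an acetal instead of by conjugate addition. From 24, silylation (Me3SiCl, Et3N) gives the trimethylsilyl ester with the bridgehead hydroxyl also silylated, F8. Me3SiOTf-catalysed condensation of this silylated beta-hydroxy acid with the C7 carbonyl of the trione tautomer of 29 (CH2Cl2, −78 °C) gives the bridgehead silyl ether of the target, F9. Desilylation with HF·pyridine returns to the route at 32.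

## Further compounds

F1 | step 15 | bridged diol: 21 with the cage ketone reduced to a secondary carbinol (mixture at that carbon) | COCOCC1=C[C@]3(O)C[C@H]4C(C)(C)O[C@@](CC=C(C)C)(C3O)[C@@]14O[Si](CC)(CC)CC
F2 | step 6 | tert-butyl (2R,4R)-4-allyl-5,5-dimethyl-2-(3-methylbut-2-en-1-yl)-3-oxotetrahydrofuran-2-carboxylate | C=CC[C@@H]1C(C)(C)O[C@@](CC=C(C)C)(C(=O)OC(C)(C)C)C1=O
F3 | step 8 | tert-butyl 7,7a-dihydroxy-3,3-dimethyl-1-(3-methylbut-2-en-1-yl)octahydroisobenzofuran-1-carboxylate (cis-fused, mixture at C7) | OC1CCC[C@H]4C(C)(C)O[C@@](CC=C(C)C)(C(=O)OC(C)(C)C)[C@@]14O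
F4 | step 19 | 2,6-dimethoxy-1,4-benzoquinone | COC1=CC(=O)C=C(OC)C1=O
F5 | step 19 | 2-hydroxy-6-methoxy-1,4-benzoquinone | COC1=CC(=O)C=C(O)C1=O
F6 | step 19 | 7-methoxy-2,2-dimethyl-2H-chromene-5,8-dione | COC1=CC(=O)C2=C(OC(C)(C)C=C2)C1=O
F7 | step 19 | 7-hydroxy-2,2-dimethyl-2H-chromene-5,8-dione | OC1=CC(=O)C2=C(OC(C)(C)C=C2)C1=O
F8 | step 22 | trimethylsilyl ester of 24 with the bridgehead hydroxyl as trimethylsilyl ether | C[Si](C)(C)OC(=O)C1=C[C@]3(O[Si](C)(C)C)C[C@H]4C(C)(C)O[C@@](CC=C(C)C)(C3=O)[C@@]14O[Si](CC)(CC)CC
F9 | step 22 | bridgehead trimethylsilyl ether of 32 | CC(C)=CC[C@H]1C(=O)C2=C(OC(C)(C)C=C2)C(=O)[C@@]12OC(=O)C1=C[C@]3(O[Si](C)(C)C)C[C@H]4C(C)(C)O[C@@](CC=C(C)C)(C3=O)[C@@]14O2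
A1 | alternative 1 | bicyclic diazoketone with a 1,1-dimethylallyl ether side chain | COC(=O)C1=C[C@]3(O[Si](CC)(CC)CC)C[C@@H](C(C)(C)OC(C)(C)C=C)[C@@]1(O[Si](CC)(CC)CC)C(=[N+]=[N-])C3=O
A2 | alternative 1 | bis-silylated caged methyl ester | COC(=O)C1=C[C@]3(O[Si](CC)(CC)CC)C[C@H]4C(C)(C)O[C@@](CC=C(C)C)(C3=O)[C@@]14O[Si](CC)(CC)CC
A3 | alternative 2 | acid chloride tethered to a 1,4-disiloxycyclohexa-1,3-diene ester | COC(=O)C1=C(O[Si](C)(C)C(C)(C)C)[C@H](C(C)(C)OC(CC=C(C)C)C(Cl)=O)CC(O[Si](C)(C)C(C)(C)C)=C1
A4 | alternative 2 | tetrahydrofuran-fused 2-vinylcyclobutanone | COC(=O)[C@@]12C=C(O[Si](C)(C)C(C)(C)C)C[C@H]3C(C)(C)O[C@@](CC=C(C)C)(C1=O)[C@@]23O[Si](C)(C)C(C)(C)C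
A5 | alternative 3 | alpha-phenylselanyl alpha-alkoxy cyclohexenone with exocyclic methylene on the tetrahydrofuran | COC(=O)C1=CC(OCOC)([Se]c2ccccc2)C(=O)[C@]3(CC=C(C)C)OC(C)(C)C(=C)[C@]13O
A6 | alternative 3 | caged methyl ester with MOM-protected bridgehead carbinol | COC(=O)C1=C[C@]3(OCOC)C[C@H]4C(C)(C)O[C@@](CC=C(C)C)(C3=O)[C@@]14O
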